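All runs are simulated on assumed constants, noise included.

If the spring and autumn runs are followed to their ends, product stops rising with substrate still present: the autumn run stands near 49.4% from 0.833 min on. Its left-handed substrate reads 25.4%, half of the substrate left, so exchange appears to hold the two substrates level. The late autumn readings give a selectivity factor of 1.96, hence a product excess of 32.4%.

in all of them: left-handed substrate 0.50 M; right-handed substrate 0.50 M; racemization catalyst 6.5 mM; impurity 0.19 mM; added ligand 13 mM
- spring: reagent 1 M; free catalyst 0.34 mM; run made earlier
- autumn: reagent 1 M; free catalyst 0.75 mM; run made earlier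
- flask: reagent 1.00 M; free catalyst 0.50 mM; time 2.5 min

| run | time / min | left-handed product / % | right-handed product / % | left-handed substrate / % |
|---|---|---|---|---|
| spring | 0.200 | 6.5 | 3.2 | 42.3 |
| spring | 0.333 | 10.3 | 3.9 | 41.3 |
| spring | 0.500 | 13.7 | 5.5 | 40.2 |
| spring | 0.833 | 15.9 | 6.2 | 37.8 |
| spring | 1.50 | 17.4 | 9.1 | 37.6 |
| spring | 2.50 | 18.5 | 9.1 | 36.2 |
| autumn | 0.167 | 22.2 | 10.6 | 32.2 |
| autumn | 0.500 | 29.1 | 15.3 | 28.0 |
| autumn | 0.833 | 32.1 | 15.8 | 25.5 |
| autumn | 1.33 | 31.2 | 17.4 | 26.4 |
| autumn | 2.00 | 34.8 | 17.7 | 25.8 |
| autumn | 2.50 | 32.8 | 15.9 | 25.4 |

(scatter of a reading: 1 percentage point)

- left-handed product and right-handed product together, in percent of the left-handed substrate and right-handed substrate charged together, at 2.5 min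
- excess of left-handed product over right-handed product in the product at 2.5 min
- whether the exchange between left-handed substrate and right-handed substrate keeps pace with the reaction: how far the product's excess at 2.5 min gets from its value without exchange to its value with instant exchange (above 80% keeps pace, below 20% hardly takes part, else lags behind)

- free catalyst is single-handed; left-handed substrate and right-handed substrate are mirror images of each other, charged as a racemate, each of them at the stated concentration
- what was read earlier has a scatter of 1 percentage point, one standard deviation
- an excess is the difference of the two amounts in percent of their sum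
- an excess is below zero if the other one leads

My reckoning assumes, unproved as yet, that each impurity takes one catalyst for good and that reagent also disappears by a route second order in itself. In the first instants of the flask, impurity is taken to remove its equal of free catalyst, leaving 0.310 mM of live catalyst. In the middle, reagent is shared. With B and s the fractions of reagent and of both substrates together remaining, equal charges give dB/ds = 1 + rB/s, where r is the loss route over the catalysed route at the start. Setting B to zero for the end of the balance gives s = r^(1/(1 − r)).

The autumn plateau, solved for r, gives 2.06. Multiplying by its live catalyst gives 1.16 mM, the break-even catalyst: the live catalyst at which both routes use reagent equally at the start. Dividing it by a flask's live catalyst gives that flask's r, with reagent and substrates held at these charges and the loss route unchanged. The spring run then reckons to 26.3%, against a last reading of 27.6%. For the flask, r is 3.73, so the loss route leads at first, and the yield reckons to 38.3%. The runs flatten by 1.50 min, earlier than the time asked.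

The forecast gives 38% (34% to 42%), an excess of 34% (30% to 38%) and exchange that keeps pace, reading the plateau thus: “so the catalyst dies and yield is set by its loading”. My reckoning reaches a like yield through reagent instead, and a lower excess of 32.4%.

The flask gives a yield of 38.4%, an excess of 33.0%, and exchange that keeps pace, 95% of the way.

    2 reagent → homo dimer (k = 0.0950 L mol⁻¹ s⁻¹)
    free catalyst + impurity → spent catalyst (k = 21000 L mol⁻¹ s⁻¹)
    racemization catalyst + added ligand ⇌ idle complex (K = 570 L mol⁻¹, k = 8.70 L mol⁻¹ s⁻¹)
    reagent + free catalyst + right-handed substrate → free catalyst + right-handed product (k = 110 L² mol⁻² s⁻¹)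
    left-handed substrate + racemization catalyst ⇌ right-handed substrate + racemization catalyst, rate k5*[racemization catalyst]*[left-handed substrate] forward; the back reaction follows from the equilibrium constant (k = 220 L mol⁻¹ s⁻¹)
    reagent + free catalyst + left-handed substrate → free catalyst + left-handed product (k = 220 L² mol⁻² s⁻¹)

At 0.0456 min, reagent goes to homo dimer 3.7 times as fast as to left-handed product, and at 2.50 min that ratio is 0.0099. By then reagent stands at 0.109% of its own charge, homo dimer at 0.307 M, and free catalyst at 62.0% of the catalyst charged. In the neighbour flask with 4.8 × 10⁻⁴ M of impurity, live catalyst is 0.0200 mM, so break-even catalyst gives r = 57.8 and a yield of 6.90%. The computed yield there is 7.34%.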